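**Retrosynthetic overview**
1. Structural feature: in the benzopyran, fusion carbon C4a (which bears C4) sits directly beside C5–OMe, and the next fusion carbon C8a bears O1. A 3-methoxyaryne imposes exactly this order, carbon near the methoxy group and oxygen far from it, when a C=O group adds across it.
2. Last disconnection: one acidic hydrolysis frees C7–OH from a MOM ether and the anisyl-side C=O of the 1,2-dione from a dimethyl ketal.
3. Key disconnection: the 2,2-dimethylpyran ring is cut at O1–C8a, C4–C4a and O1–C2. This leads back to the C4a,C8a-aryne (from an ortho-silylaryl triflate) and 3-methylbut-2-enal.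
4. Aryne precursor: 5-bromovanillin supplies all six ring positions (OH → OTf at C4a, OMe = C5, CHO → C7–O by Baeyer–Villiger oxidation, Br → SiMe3 at C8a). The C6–acyl bond comes from lithiation between the two oxygens and acylation with the ketal ester of 4-methoxybenzoylformate.
5. Ring order: both benzene rings are bought. The pyran is the only ring made, in the penultimate step.

Key step: step 9

Assumptions:
- The target has no stereocentre and is treated as the open, hydrogen-bonded 2-hydroxybenzil of the SMILES.
- Methyl rather than ethyl 4-methoxybenzoylformate is bought, so that ketalisation in methanol cannot scramble the ester.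
- The α,α-dimethoxy ketones 11, 12, 13 and 18 are prone to Norrish α-cleavage and are handled in amber glassware.

**Step 1**
Reactants: 1 5-bromovanillin
Product: 2 4-(benzyloxy)-3-bromo-5-methoxybenzaldehyde
Conditions: BnBr, K2CO3, DMF, 60 °C
Reagents that add atoms: benzyl bromide, BrCc1ccccc1
Why: Williamson ether synthesis on an acidic para-formyl phenol should be clean, and benzyl is chosen because it withstands peracid, MOMCl and organolithium reagents and later leaves under neutral hydrogenolysis.

**Step 2**
Reactants: 2 4-(benzyloxy)-3-bromo-5-methoxybenzaldehyde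
Product: 4 4-(benzyloxy)-3-bromo-5-methoxyphenol, via aryl formate 3 (not isolated)
Conditions: mCPBA, CH2Cl2, 0 °C → rt; reductive and NaHCO3 wash; then K2CO3 (cat.), MeOH, rt
Reagents that add atoms: 3-chloroperbenzoic acid, OOC(=O)c1cccc(Cl)c1
Why: Baeyer–Villiger oxidation, in which the aryl group carrying the para-alkoxy donor should migrate in the Criegee adduct in preference to hydride, and the aryl formate is then transesterified by methanol under mild base without touching the bromide or the benzyl ether.

**Step 3**
Reactants: 4 4-(benzyloxy)-3-bromo-5-methoxyphenol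
Product: 5 2-(benzyloxy)-1-bromo-3-methoxy-5-(methoxymethoxy)benzene
Conditions: MOMCl, i-Pr2NEt, CH2Cl2, 0 °C → rt
Reagents that add atoms: chloromethyl methyl ether, COCCl
Why: O-alkylation of the only free phenol with the oxocarbenium-type electrophile MOMCl gives an acetal that is inert to organolithiums and serves as directing group in step 6.

**Step 4**
Reactants: 5 2-(benzyloxy)-1-bromo-3-methoxy-5-(methoxymethoxy)benzene
Product: 7 [2-(benzyloxy)-3-methoxy-5-(methoxymethoxy)phenyl]trimethylsilane, via aryllithium 6 (not isolated)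
Conditions: n-BuLi, THF, −78 °C; then TMSCl, −78 °C → rt
Reagents that add atoms: chlorotrimethylsilane, C[Si](C)(C)Cl
Why: Bromine–lithium exchange at −78 °C is faster than any ring or benzylic deprotonation, and TMSCl silylates the aryllithium before it can rearrange, which places silicon on the future C8a.

**Step 5**
Reactants: 8 methyl 2-(4-methoxyphenyl)-2-oxoacetate (methyl 4-methoxybenzoylformate)
Product: 9 methyl 2,2-dimethoxy-2-(4-methoxyphenyl)acetate
Conditions: HC(OMe)3, H2SO4 (cat.), MeOH, reflux
Reagents that add atoms: trimethyl orthoformate, COC(OC)OC; methanol, CO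
Why: Acid-catalysed ketalisation, in which the ester-activated ketone passes through a p-anisyl-stabilised oxocarbenium ion and the orthoformate consumes the water, so the equilibrium is pulled to the ketal while the methyl ester cannot scramble in methanol.

**Step 6**
Reactants: 7 [2-(benzyloxy)-3-methoxy-5-(methoxymethoxy)phenyl]trimethylsilane; 9 methyl 2,2-dimethoxy-2-(4-methoxyphenyl)acetate
Product: 11 1-[3-(benzyloxy)-2-methoxy-6-(methoxymethoxy)-4-(trimethylsilyl)phenyl]-2,2-dimethoxy-2-(4-methoxyphenyl)ethan-1-one, via aryllithium 10 (not isolated)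
Conditions: n-BuLi, THF, 0 °C; then 9, −78 → 0 °C; aq. NH4Cl
Reagents that add atoms: none
Why: Directed ortho-metalation followed by nucleophilic acyl substitution, in which the C–H between OMe and OMOM is the most acidic and doubly coordinated site while the other position ortho to OMOM is shielded by SiMe3, and, as in the known acylation of aryllithiums by dialkoxyacetates, the chelated tetrahedral adduct and the congested ketone should prevent a second addition.

**Step 7**
Reactants: 11 1-[3-(benzyloxy)-2-methoxy-6-(methoxymethoxy)-4-(trimethylsilyl)phenyl]-2,2-dimethoxy-2-(4-methoxyphenyl)ethan-1-one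
Product: 12 1-[3-hydroxy-2-methoxy-6-(methoxymethoxy)-4-(trimethylsilyl)phenyl]-2,2-dimethoxy-2-(4-methoxyphenyl)ethan-1-one
Conditions: H2 (1 atm), Pd/C, EtOAc, rt
Reagents that add atoms: none
Why: Catalytic hydrogenolysis of the aryl benzyl ether runs under neutral conditions at which the twisted, doubly ortho-substituted ketone, the quaternary ketal carbon, the MOM ether and the aryl–silicon bond should stay untouched.

**Step 8**
Reactants: 12 1-[3-hydroxy-2-methoxy-6-(methoxymethoxy)-4-(trimethylsilyl)phenyl]-2,2-dimethoxy-2-(4-methoxyphenyl)ethan-1-one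
Product: 13 3-[2,2-dimethoxy-2-(4-methoxyphenyl)acetyl]-2-methoxy-4-(methoxymethoxy)-6-(trimethylsilyl)phenyl trifluoromethanesulfonate
Conditions: Tf2O, pyridine, CH2Cl2, 0 °C
Reagents that add atoms: trifluoromethanesulfonic anhydride, O=S(=O)(OS(=O)(=O)C(F)(F)F)C(F)(F)F
Why: O-sulfonylation with Tf2O and pyridine is the standard last step towards ortho-silylaryl triflates, works for phenols flanked by OMe and SiMe3, and the basic medium protects the MOM ether and the ketal.

**Step 9**
Reactants: 13 3-[2,2-dimethoxy-2-(4-methoxyphenyl)acetyl]-2-methoxy-4-(methoxymethoxy)-6-(trimethylsilyl)phenyl trifluoromethanesulfonate; 14 3-methylbut-2-enal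
Product: 18 1-[5-methoxy-7-(methoxymethoxy)-2,2-dimethyl-2H-chromen-6-yl]-2,2-dimethoxy-2-(4-methoxyphenyl)ethan-1-one, via aryne 15 (not isolated), via benzoxete 16 (not isolated), via ortho-quinone methide 17 (not isolated)
Conditions: CsF (3 equiv), 14 (5 equiv), MeCN, rt, slow addition of 13, amber flask
Reagents that add atoms: none
Why: Fluoride attacks silicon and triflate leaves to give aryne 15, the carbonyl oxygen of 14 adds to C8a, and the aryl anion left at C4a collapses on the dimethylallyl-stabilised oxocarbenium carbon (C4) to benzoxete 16, a formal [2+2] addition. Four-electron electrocyclic opening of the oxete gives ortho-quinone methide 17, whose Z-configured 1-oxatriene closes by a thermal disrotatory oxa-6π electrocyclisation that forms O1–C2, makes the six-membered pyran with C3=C4 in place and restores aromaticity. The closest known reaction type is the conversion of arynes from ortho-silylaryl triflates with α,β-unsaturated aldehydes into 2H-chromenes, related to aryne insertion into formamide C=O bonds. No stereocentre arises, because C2 carries two methyl groups and the stereocentre of 16 is lost on ring opening. The step needs regioselective addition, and the C5 methoxy group secures it by inductive withdrawal and aryne distortion, which make C8a the electrophilic terminus and stabilise charge at C4a, while the remote C7 OMOM group exerts only a weak opposing bias, as in 3,5-dialkoxyarynes that still obey the 3-alkoxy rule. It also needs chemoselectivity, which rests on the non-enolisable, hindered C6 ketone and on excess enal with a low aryne concentration, so that 17 cyclises before a second aryne can intercept it.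

**Step 10**
Reactants: 18 1-[5-methoxy-7-(methoxymethoxy)-2,2-dimethyl-2H-chromen-6-yl]-2,2-dimethoxy-2-(4-methoxyphenyl)ethan-1-one
Product: 19 1-(7-hydroxy-5-methoxy-2,2-dimethyl-2H-chromen-6-yl)-2-(4-methoxyphenyl)ethane-1,2-dione (target)
Conditions: 2 M aq. HCl, THF, 45 °C
Reagents that add atoms: water, O
Why: Acid-catalysed acetal hydrolysis, in which the MOM ether ortho to the ketone and the ketal (oxocarbenium ion stabilised by the p-anisyl ring) are both cleaved by dilute aqueous acid that 2,2-dimethyl-2H-chromenes tolerate, and the freed C7 hydroxyl is held by a hydrogen bond to the C6 carbonyl group.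

**Compound list**
1 | 5-bromovanillin (3-bromo-4-hydroxy-5-methoxybenzaldehyde) | COc1cc(C=O)cc(Br)c1O | starting material
2 | 4-(benzyloxy)-3-bromo-5-methoxybenzaldehyde | COc1cc(C=O)cc(Br)c1OCc1ccccc1 | intermediate
3 | 4-(benzyloxy)-3-bromo-5-methoxyphenyl formate | COc1cc(OC=O)cc(Br)c1OCc1ccccc1 | intermediate
4 | 4-(benzyloxy)-3-bromo-5-methoxyphenol | COc1cc(O)cc(Br)c1OCc1ccccc1 | intermediate
5 | 2-(benzyloxy)-1-bromo-3-methoxy-5-(methoxymethoxy)benzene | COc1cc(OCOC)cc(Br)c1OCc1ccccc1 | intermediate
6 | [2-(benzyloxy)-3-methoxy-5-(methoxymethoxy)phenyl]lithium | COc1cc(OCOC)cc([Li])c1OCc1ccccc1 | intermediate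
7 | [2-(benzyloxy)-3-methoxy-5-(methoxymethoxy)phenyl]trimethylsilane | COc1cc(OCOC)cc([Si](C)(C)C)c1OCc1ccccc1 | intermediate
8 | methyl 2-(4-methoxyphenyl)-2-oxoacetate | COC(=O)C(=O)c1ccc(OC)cc1 | starting material
9 | methyl 2,2-dimethoxy-2-(4-methoxyphenyl)acetate | COC(=O)C(OC)(OC)c1ccc(OC)cc1 | intermediate
10 | [3-(benzyloxy)-2-methoxy-6-(methoxymethoxy)-4-(trimethylsilyl)phenyl]lithium | COc1c([Li])c(OCOC)cc([Si](C)(C)C)c1OCc1ccccc1 | intermediate
11 | 1-[3-(benzyloxy)-2-methoxy-6-(methoxymethoxy)-4-(trimethylsilyl)phenyl]-2,2-dimethoxy-2-(4-methoxyphenyl)ethan-1-one | COc1ccc(cc1)C(OC)(OC)C(=O)c1c(OCOC)cc([Si](C)(C)C)c(OCc2ccccc2)c1OC | intermediate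
12 | 1-[3-hydroxy-2-methoxy-6-(methoxymethoxy)-4-(trimethylsilyl)phenyl]-2,2-dimethoxy-2-(4-methoxyphenyl)ethan-1-one | COc1ccc(cc1)C(OC)(OC)C(=O)c1c(OCOC)cc([Si](C)(C)C)c(O)c1OC | intermediate
13 | 3-[2,2-dimethoxy-2-(4-methoxyphenyl)acetyl]-2-methoxy-4-(methoxymethoxy)-6-(trimethylsilyl)phenyl trifluoromethanesulfonate | COc1ccc(cc1)C(OC)(OC)C(=O)c1c(OCOC)cc([Si](C)(C)C)c(OS(=O)(=O)C(F)(F)F)c1OC | intermediate
14 | 3-methylbut-2-enal (prenal) | CC(C)=CC=O | starting material
15 | 4-[2,2-dimethoxy-2-(4-methoxyphenyl)acetyl]-3-methoxy-5-(methoxymethoxy)-1,2-didehydrobenzene (aryne, triple bond between the future C4a and C8a) | COc1ccc(cc1)C(OC)(OC)C(=O)C1=C(OC)C#CC=C1OCOC | intermediate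
16 | 2H-benzoxete adduct, O on C8a and CH(CH=CMe2) on C4a (racemic, transient) | COc1ccc(cc1)C(OC)(OC)C(=O)c1c(OCOC)cc2OC(C=C(C)C)c2c1OC | intermediate
17 | (6Z)-4-[2,2-dimethoxy-2-(4-methoxyphenyl)acetyl]-5-methoxy-3-(methoxymethoxy)-6-(3-methylbut-2-en-1-ylidene)cyclohexa-2,4-dien-1-one | COc1ccc(cc1)C(OC)(OC)C(=O)C1=C(OC)/C(=C/C=C(C)C)C(=O)C=C1OCOC | intermediate
18 | 1-[5-methoxy-7-(methoxymethoxy)-2,2-dimethyl-2H-chromen-6-yl]-2,2-dimethoxy-2-(4-methoxyphenyl)ethan-1-one | COc1ccc(cc1)C(OC)(OC)C(=O)c1c(OCOC)cc2OC(C)(C)C=Cc2c1OC | intermediate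
19 | 1-(7-hydroxy-5-methoxy-2,2-dimethyl-2H-chromen-6-yl)-2-(4-methoxyphenyl)ethane-1,2-dione | COc1ccc(C(=O)C(=O)c2c(O)cc3c(c2OC)C=CC(C)(C)O3)cc1 | target

**Step count**
Total steps: 10. Longest linear sequence: 9 (steps 1–4 and 6–10). Step 5 is a one-step side branch.

**Steps most likely to fail**

1. Step 9.
   - What may go wrong: the aryne may be consumed by an ene reaction with the allylic methyl C–H bonds of the enal. The basic fluoride medium may drive dienolate self-condensation of the enal. The zwitterion may close at the γ-carbon in a formal [4+2] sense. The quinone methide may be intercepted by a second aryne.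
   - Fallback: it sets out from 13 and replaces the enal by a carbonyl partner that has none of these pathways. CsF in DMF generates the same aryne 15, and the formamide C=O inserts with the same orientation. This gives 4-[2,2-dimethoxy-2-(4-methoxyphenyl)acetyl]-6-[(dimethylamino)methylidene]-5-methoxy-3-(methoxymethoxy)cyclohexa-2,4-dien-1-one F1.
   - Aqueous work-up hydrolyses it to 3-[2,2-dimethoxy-2-(4-methoxyphenyl)acetyl]-6-hydroxy-2-methoxy-4-(methoxymethoxy)benzaldehyde F2.
   - A Petasis borono-Mannich reaction of F2 with 2-methylprop-1-enylboronic acid and dibenzylamine (dioxane, 90 °C) should give the 1-(dibenzylamino)-3-methylbut-2-enyl phenol F3. On heating this loses the amine, regenerates 17 and closes to the chromene, so the fallback comes back to the route at 18.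

2. Step 6.
   - What may go wrong: the doubly ortho-substituted aryllithium may add too slowly to the neopentyl-like ester carbonyl, so that it is protonated or decomposes on warming. Benzylic metalation of the benzyl ether may compete during a prolonged lithiation.
   - Fallback: it sets out from 9 and 7 and exchanges acyl substitution for aldehyde addition followed by oxidation. i-Bu2AlH (toluene, −78 °C) reduces 9 to 2,2-dimethoxy-2-(4-methoxyphenyl)acetaldehyde F4.
   - Aryllithium 10, made from 7 as before, adds to this smaller and more reactive electrophile at −78 °C. The product is racemic 1-[3-(benzyloxy)-2-methoxy-6-(methoxymethoxy)-4-(trimethylsilyl)phenyl]-2,2-dimethoxy-2-(4-methoxyphenyl)ethan-1-ol F5.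
   - Dess–Martin periodinane (CH2Cl2, NaHCO3) oxidises F5 to the ketone, and the route is rejoined at 11.

3. Step 10.
   - What may go wrong: the liberated C7 phenol may trap the ketal-derived oxocarbenium ion to a cyclic mixed ketal that stalls the hydrolysis. Prolonged Brønsted acid may hydrate or oligomerise the electron-rich C3=C4 alkene.
   - Fallback: it sets out from 18 and separates the two unmaskings, avoiding aqueous mineral acid. Catalytic I2 in acetone (rt) moves the two methoxy groups to the solvent by ketal exchange. This gives 1-[5-methoxy-7-(methoxymethoxy)-2,2-dimethyl-2H-chromen-6-yl]-2-(4-methoxyphenyl)ethane-1,2-dione F6, in which no oxocarbenium ion is left for the phenol to trap.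
   - The phenolic MOM ether is then removed with silica-supported NaHSO4 in CH2Cl2 at rt, and the route is rejoined at 19.

**Further compounds**
F1 | step 9 | 4-[2,2-dimethoxy-2-(4-methoxyphenyl)acetyl]-6-[(dimethylamino)methylidene]-5-methoxy-3-(methoxymethoxy)cyclohexa-2,4-dien-1-one | COc1ccc(cc1)C(OC)(OC)C(=O)C1=C(OC)C(=CN(C)C)C(=O)C=C1OCOC
F2 | step 9 | 3-[2,2-dimethoxy-2-(4-methoxyphenyl)acetyl]-6-hydroxy-2-methoxy-4-(methoxymethoxy)benzaldehyde | COc1ccc(cc1)C(OC)(OC)C(=O)c1c(OCOC)cc(O)c(C=O)c1OC
F3 | step 9 | 1-{3-[1-(dibenzylamino)-3-methylbut-2-en-1-yl]-4-hydroxy-2-methoxy-6-(methoxymethoxy)phenyl}-2,2-dimethoxy-2-(4-methoxyphenyl)ethan-1-one (racemic) | COc1ccc(cc1)C(OC)(OC)C(=O)c1c(OCOC)cc(O)c(C(C=C(C)C)N(Cc2ccccc2)Cc2ccccc2)c1OC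
F4 | step 6 | 2,2-dimethoxy-2-(4-methoxyphenyl)acetaldehyde | COc1ccc(cc1)C(OC)(OC)C=O
F5 | step 6 | 1-[3-(benzyloxy)-2-methoxy-6-(methoxymethoxy)-4-(trimethylsilyl)phenyl]-2,2-dimethoxy-2-(4-methoxyphenyl)ethan-1-ol (racemic) | COc1ccc(cc1)C(OC)(OC)C(O)c1c(OCOC)cc([Si](C)(C)C)c(OCc2ccccc2)c1OC
F6 | step 10 | 1-[5-methoxy-7-(methoxymethoxy)-2,2-dimethyl-2H-chromen-6-yl]-2-(4-methoxyphenyl)ethane-1,2-dione | COc1ccc(cc1)C(=O)C(=O)c1c(OCOC)cc2OC(C)(C)C=Cc2c1OC
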